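## Structural features

The target 13 is a single cyclohexene ring. Its trisubstituted C1=C2 bond carries the exocyclic methylene C7 (as a benzoate) on C1 and a hydrogen on C2; these locants are used throughout, with C3–C6 the carbinol carbons. C3–C6 are four contiguous secondary carbinol stereocentres, (3S,4S,5R,6R), with all four oxygens on the same face of the ring. Only O5 is benzoylated, while O3, O4 and O6 are free. C3 and C6 are both allylic and para to each other, and C4/C5 form a cis-diol between them. The fragile points are the O5 benzoate (flanked by two cis hydroxyls, so it can migrate under base), the allylic carbinols at C3 and C6 (ionisable under acid), and the ring as a whole, which aromatises by loss of water or benzoic acid once a carbonyl is present. The skeleton is trivial; the difficulty is to put four oxygens on one face in one absolute sense and to acylate only the central O5. The key step exploits the fact that C7 on C1 plus oxygens on the para carbons C3 and C6 is the pattern of a 2-substituted p-benzoquinone. With the C3 carbonyl masked as a ketal, the unsubstituted C4=C5 enone bond is the only place where the cis O4/O5 pair must be added, and the C3 and C6 carbonyls are then reduced in turn.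

## Logic of the disconnections

13 to 12. The C3–H bond is cut, so the C3 carbinol becomes a ketone conjugated with C1=C2. This removes one stereocentre and uses the three cis oxygens at C4–C6 as the controlling element. The forward step needs 1,2-delivery of hydride to the face opposite O4, O5 and O6, in a medium that leaves the O5 ester in place.

12 to 11. The C3 carbonyl is traced to a ketal, cutting the two C3–O bonds to the auxiliary 6. The ketal keeps C3 and C6 distinct and prevents an ene-dione that would tautomerise to an arene. The forward step needs a hydrolysis that spares two benzoates and the allylic C6 carbinol.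

11 to 10. The C6–H bond is cut, so the C6 carbinol becomes the dienone-derived ketone. The forward step needs 1,2-reduction from the face opposite O5 and O4, cold enough that the neighbouring ester does not migrate.

10 to 9 and 4. The O5–acyl bond is cut here because in 9 only O4 and O5 are free and they differ sharply: O4 is neopentyl-like beside the spiro ketal carbon. The forward step needs monoacylation without enolisation toward C5.

9 to 7 (through 8). The C4–O and C5–O bonds are cut together, the retron of a suprafacial cis-dihydroxylation. Two stereocentres disappear and the precursor is a flat dienone. The forward step must pick C4=C5 over C1=C2, pick one face under the influence of the ketal, and stop at the diol.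

7 to 5 and 6. The two ketal C–O bonds to the auxiliary are cut (ketal exchange). The achiral dimethyl ketal is what dearomatisation in an alcohol delivers, and the auxiliary is attached afterwards. The forward step needs anhydrous acid so that the quinone is not released.

5 to 3 and 4. The O7–acyl bond is cut. This ester is part of the target, so no protecting group is spent. The forward step is an ordinary acylation of the only hydroxyl.

3 to 2. The C3–O bond to the second alkoxy group is cut, the retron of oxidative dearomatisation. All ring carbons, C7 and both para oxygens then sit in a simple arene. The forward step needs the solvent alcohol to attack para to the phenol oxygen.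

2 to 1. A C7–H bond is cut, tracing the benzylic alcohol to the commercial aldehyde. The forward step is a chemoselective hydride reduction.

## Other disconnections considered

Alternative 1: The ring is cut at C1–C2 and C5–C6. C1, C6 and C7 come from 3-acryloyloxazolidin-2-one A2; C2–C5 and the O5 oxygen come from furan A1.
- Forward step: [Cu(t-Bu-box)](SbF6)2, a bis(oxazoline) complex of divalent copper, chelates A2 and steers A1 into an endo Diels–Alder reaction to give the oxa-bridged adduct A3. LiN(SiMe3)2 would then open the bridge by β-elimination to the dienol A4, which has C1=C2 and the C5 carbinol of the right hand.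
- In favour: absolute control comes from a catalyst with a well-understood chelate model. On this point the alternative is better than the chosen plan, whose control element is an untested auxiliary effect. C7 arrives at a useful oxidation level and C1=C2 falls where needed.
- Against: C6 is a methylene in A3 and A4, so the fourth ring oxygen needs a late allylic C–H oxidation cis to O5. The C3=C4 dihydroxylation would have to occur syn to O5, against the usual anti preference. A3 is prone to cycloreversion, and the imide must still be reduced and benzoylated.
- Comparison: structurally, the chosen plan starts with all four ring oxygens and C7 in place and closes no ring; the alternative builds the ring but lacks O6. Mechanistically, it is a catalyst-controlled concerted cycloaddition against an auxiliary-controlled metal-oxo addition. In step count it is probably equal to or longer than nine once O6 and the all-cis sense are dealt with.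

Alternative 2: The ring is cut at C3–C4 and C5–C6. C6–C1=C2–C3 come from (1E,3E)-1,4-diacetoxybuta-1,3-diene A5 and C4–C5 from vinylene carbonate A6.
- Forward step: a thermal endo Diels–Alder reaction gives the meso all-cis adduct A7.
- In favour: all four ring stereocentres are set with the all-cis relation in one concerted step. Here the alternative is better than the chosen plan, which needs three separate face-selective events for the same relation.
- Against: A7 has no C7 and no absolute sense. A desymmetrising monoacylation would have to find one of four hydroxyls. C7 must then be attached to a vinylic CH of a symmetric alkene, for example by oxidising one allylic carbinol to an enone, a Morita–Baylis–Hillman hydroxymethylation and re-reduction, which destroys and remakes a stereocentre. Distinguishing O3/O6 and O4/O5 needs heavy protecting-group traffic, and the cycloaddition of the sluggish dienophile A6 needs forcing heat.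
- Comparison: better on relative configuration, equal on availability of starting materials, worse on C7, on differentiation of O5 and on step count.

Alternative 3: The two C–O bonds at C5 and C6 are cut and the ring is traced to bromobenzene A8, whose bromine marks C1.
- Forward step: whole-cell oxidation with E. coli JM109(pDTG601), expressing toluene dioxygenase, gives the diene diol A9. Its C5 and C6 centres match those of 13, and C1=C2 and C3=C4 are already in place.
- In favour: two stereocentres arrive as a single enantiomer in one step from an arene. On absolute control this is clearly better than the chosen plan, and on step count it is equal or somewhat better. The vinyl bromide accepts C7 by a Stille coupling or carbonylation with Pd(PPh3)4 (zerovalent palladium), and C3=C4 is the only electron-rich alkene left for the second dihydroxylation.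
- Against: after protection of the diol of A9, OsO4 is expected to add anti to it, whereas 13 needs the syn, all-cis result. That calls for a hydrogen-bond-directed dihydroxylation or an inversion sequence. Fermentation capacity is needed, and O5 must still be told apart from O3, O4 and O6.
- Comparison: both plans rest on one uncertain face-selective dihydroxylation. The chosen plan is ordinary bench chemistry throughout and differentiates O5 through the ketone/ketal environment. The alternative wins on enantiopurity.

Key step: step 5

Assumption: facial induction by the trans-diphenyldioxolane rests on a conformational model (argued in step 5), not on precedent; the route requires the ring stereocentres of 9, and the hand of the auxiliary is the variable that would be set to deliver them.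

## Route

Step 1
Reactants: 1 2-hydroxy-5-methoxybenzaldehyde
Product: 2 2-(hydroxymethyl)-4-methoxyphenol
Conditions: NaBH4, MeOH, 0 °C; NH4Cl (aq)
Reagents that add atoms: none
Why: Borohydride reduction of an aryl aldehyde; the phenol is only deprotonated and the aryl ether is inert, and no stereocentre is formed.

Step 2
Reactants: 2 2-(hydroxymethyl)-4-methoxyphenol
Product: 3 2-(hydroxymethyl)-4,4-dimethoxycyclohexa-2,5-dien-1-one
Conditions: PhI(OAc)2, MeOH, 0 °C; NaHCO3 (aq)
Reagents that add atoms: methanol, CO
Why: Oxidative dearomatisation of a para-alkoxyphenol by trivalent iodine; the solvent alcohol adds at the para carbon, where the developing cation is stabilised by the methoxy oxygen, giving the quinone monoketal with the ketone next to the carbon bearing C7. The primary alcohol is not oxidised by this reagent in the absence of a nitroxyl co-catalyst.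

Step 3
Reactants: 3 2-(hydroxymethyl)-4,4-dimethoxycyclohexa-2,5-dien-1-one; 4 benzoyl chloride
Product: 5 (3,3-dimethoxy-6-oxocyclohexa-1,4-dien-1-yl)methyl benzoate
Conditions: pyridine, DMAP (cat.), CH2Cl2, 0 °C
Reagents that add atoms: none
Why: Nucleophile-catalysed acylation of the only hydroxyl; the dienone and the dimethyl ketal tolerate mild amine base, and the O7 benzoate is already the ester of the target.

Step 4
Reactants: 5 (3,3-dimethoxy-6-oxocyclohexa-1,4-dien-1-yl)methyl benzoate; 6 threo-1,2-diphenylethane-1,2-diol, hydrobenzoin (whichever enantiomer gives 9 in step 5)
Product: 7 [8-oxo-trans-2,3-diphenyl-1,4-dioxaspiro[4.5]deca-6,9-dien-7-yl]methyl benzoate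
Conditions: BF3·OEt2 (cat.), DME, 4 Å MS, 0 °C to rt; Et3N quench
Reagents that add atoms: none
Why: Acid-catalysed ketal exchange of a quinone monoketal with a 1,2-diol, driven by chelate entropy and removal of methanol; anhydrous conditions prevent release of the quinone. The spiro carbon is not a stereocentre because the dioxolane is C2-symmetric.

Step 5
Reactants: 7 [8-oxo-trans-2,3-diphenyl-1,4-dioxaspiro[4.5]deca-6,9-dien-7-yl]methyl benzoate
Product: 9 [(9S,10R)-9,10-dihydroxy-8-oxo-trans-2,3-diphenyl-1,4-dioxaspiro[4.5]dec-6-en-7-yl]methyl benzoate, via cyclic ruthenate ester 8 (not isolated)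
Conditions: RuCl3·3H2O (cat.), CeCl3·7H2O (cat.), NaIO4, EtOAc/MeCN/H2O, 0 °C, minutes; Na2S2O3 (aq)
Reagents that add atoms: sodium periodate, [Na+].[O-]I(=O)(=O)=O (oxygen relayed through ruthenium tetroxide, O=[Ru](=O)(=O)=O, made in the flask); water, O
Why: Proposed new method: RuO4 (octavalent ruthenium, formed from RuCl3 and NaIO4) should add across C4=C5 in a concerted suprafacial [3+2] step to give the cyclic ester 8 of hexavalent ruthenium, which water hydrolyses (helped by the Lewis acid CeCl3) to 9 while periodate re-oxidises the metal; the closest known reaction types are RuO4 and OsO4 cis-dihydroxylation of enones and auxiliary-controlled conjugate additions and epoxidations of hydrobenzoin-derived quinone monoketals, whereas facial control of a dihydroxylation by this ketal is not established. No ring of the product is closed; the only ring formed is the transient five-membered metalla-diolate of 8. C4 and C5 (spiro locants C10 and C9) are created together, so their cis relation is fixed by the suprafacial mechanism, and their absolute sense must come from the trans-diphenyldioxolane. In the twist conformer that keeps both phenyl groups pseudo-equatorial, the dioxolane CH bound to the ketal oxygen on one face is tipped toward C4 with its pseudo-axial hydrogen over that face, whereas on the other face the CH is tipped away toward C2; the oxidant should therefore approach C4=C5 from the more open face, which, with the auxiliary of the appropriate hand, is the one leading to the (9S,10R) diol 9. The bias is expected to be modest, so the diastereomers would be separated at this stage. Site selectivity between the two enone bonds is needed: C1=C2 is trisubstituted, carries its substituent on the carbon where an oxo ligand must bond, and is deactivated inductively by the allylic benzoate, so C4=C5 should react first. Cleavage of the new diol, oxidation of the carbinols and attack on the benzylic C–H bonds of the auxiliary are held back by low catalyst loading, 0 °C, a contact time of minutes and a reductive quench.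

Step 6
Reactants: 9 [(9S,10R)-9,10-dihydroxy-8-oxo-trans-2,3-diphenyl-1,4-dioxaspiro[4.5]dec-6-en-7-yl]methyl benzoate; 4 benzoyl chloride
Product: 10 [(9S,10R)-9-(benzoyloxy)-10-hydroxy-8-oxo-trans-2,3-diphenyl-1,4-dioxaspiro[4.5]dec-6-en-7-yl]methyl benzoate
Conditions: 4 (1.05 equiv), pyridine, CH2Cl2, −40 to −20 °C
Reagents that add atoms: none
Why: Regioselective acylation of the less hindered secondary hydroxyl: O4 sits beside the quaternary spiro ketal carbon and its diphenyldioxolane, so O5 (α to the ketone, flanked by an sp2 carbon) should react first. The weak base and low temperature are chosen to avoid enolisation toward C5, β-elimination of O4 and acyl migration.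

Step 7
Reactants: 10 [(9S,10R)-9-(benzoyloxy)-10-hydroxy-8-oxo-trans-2,3-diphenyl-1,4-dioxaspiro[4.5]dec-6-en-7-yl]methyl benzoate
Product: 11 [(8R,9R,10R)-9-(benzoyloxy)-8,10-dihydroxy-trans-2,3-diphenyl-1,4-dioxaspiro[4.5]dec-6-en-7-yl]methyl benzoate
Conditions: NaBH4, CeCl3·7H2O, MeOH, −78 °C; AcOH quench
Reagents that add atoms: none
Why: Luche 1,2-reduction of the enone carbonyl at C6; O4 and O5 lie on one face and whichever of them is pseudo-axial blocks it, so hydride should enter from the opposite face and place O6 cis to O5 (new centre 8R). The cerium salt suppresses conjugate reduction, and the cold, briefly basic medium with an acidic quench limits benzoate migration.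

Step 8
Reactants: 11 [(8R,9R,10R)-9-(benzoyloxy)-8,10-dihydroxy-trans-2,3-diphenyl-1,4-dioxaspiro[4.5]dec-6-en-7-yl]methyl benzoate
Product: 12 [(4R,5R,6R)-5-(benzoyloxy)-4,6-dihydroxy-3-oxocyclohex-1-en-1-yl]methyl benzoate
Conditions: TFA, H2O, CH2Cl2, 0 °C
Reagents that add atoms: water, O
Why: Acid-catalysed hydrolysis of an allylic ketal through the conjugated oxocarbenium ion releases the C3 enone and the auxiliary 6 for recovery; benzoates are stable to cold aqueous acid. The ketal is removed only now, after C6 is reduced, because an ene-dione bearing C4–H and C5–H would tautomerise to a hydroquinone.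

Step 9
Reactants: 12 [(4R,5R,6R)-5-(benzoyloxy)-4,6-dihydroxy-3-oxocyclohex-1-en-1-yl]methyl benzoate
Product: 13 [(3S,4S,5R,6R)-5-(benzoyloxy)-3,4,6-trihydroxycyclohex-1-en-1-yl]methyl benzoate
Conditions: NaBH4, CeCl3·7H2O, MeOH, −78 °C; AcOH quench
Reagents that add atoms: none
Why: Luche 1,2-reduction of the C3 enone; in either half-chair one of the three cis oxygens at C4–C6 is pseudo-axial on the same face, so hydride should add from the opposite face and give the all-cis C3 carbinol (3S). Low temperature, the cerium salt and an immediate acidic quench are meant to prevent β-elimination of the O5 benzoate from 12 and its migration to O4 or O6 in 13.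

## Compound list

1 | 2-hydroxy-5-methoxybenzaldehyde | COc1ccc(O)c(C=O)c1 | starting material
2 | 2-(hydroxymethyl)-4-methoxyphenol | COc1ccc(O)c(CO)c1 | intermediate
3 | 2-(hydroxymethyl)-4,4-dimethoxycyclohexa-2,5-dien-1-one | COC1(OC)C=CC(=O)C(CO)=C1 | intermediate
4 | benzoyl chloride | O=C(Cl)c1ccccc1 | starting material
5 | (3,3-dimethoxy-6-oxocyclohexa-1,4-dien-1-yl)methyl benzoate | COC1(OC)C=CC(=O)C(COC(=O)c2ccccc2)=C1 | intermediate
6 | threo-1,2-diphenylethane-1,2-diol, hydrobenzoin (one enantiomer; the structures do not show the hand of this auxiliary, free or bound) | OC(c1ccccc1)C(O)c1ccccc1 | starting material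
7 | [8-oxo-trans-2,3-diphenyl-1,4-dioxaspiro[4.5]deca-6,9-dien-7-yl]methyl benzoate | O=C1C=CC2(OC(c3ccccc3)C(c3ccccc3)O2)C=C1COC(=O)c1ccccc1 | intermediate
8 | cyclic ester of hexavalent ruthenium (dioxo-ruthenate) spanning O4 and O5 of 9, formed and hydrolysed in the flask | O=C1[C@@H](O[Ru]3(=O)=O)[C@@H](O3)C2(OC(c4ccccc4)C(c5ccccc5)O2)C=C1COC(=O)c1ccccc1 | intermediate
9 | [(9S,10R)-9,10-dihydroxy-8-oxo-trans-2,3-diphenyl-1,4-dioxaspiro[4.5]dec-6-en-7-yl]methyl benzoate | O=C1[C@@H](O)[C@@H](O)C2(OC(c3ccccc3)C(c3ccccc3)O2)C=C1COC(=O)c1ccccc1 | intermediate
10 | [(9S,10R)-9-(benzoyloxy)-10-hydroxy-8-oxo-trans-2,3-diphenyl-1,4-dioxaspiro[4.5]dec-6-en-7-yl]methyl benzoate | O=C1[C@@H](OC(=O)c4ccccc4)[C@@H](O)C2(OC(c3ccccc3)C(c3ccccc3)O2)C=C1COC(=O)c1ccccc1 | intermediate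
11 | [(8R,9R,10R)-9-(benzoyloxy)-8,10-dihydroxy-trans-2,3-diphenyl-1,4-dioxaspiro[4.5]dec-6-en-7-yl]methyl benzoate | O=C(OCC1=CC2(OC(c3ccccc3)C(c4ccccc4)O2)[C@H](O)[C@H](OC(=O)c5ccccc5)[C@@H]1O)c6ccccc6 | intermediate
12 | [(4R,5R,6R)-5-(benzoyloxy)-4,6-dihydroxy-3-oxocyclohex-1-en-1-yl]methyl benzoate | O=C(OCC1=CC(=O)[C@H](O)[C@H](OC(=O)c2ccccc2)[C@@H]1O)c1ccccc1 | intermediate
13 | [(3S,4S,5R,6R)-5-(benzoyloxy)-3,4,6-trihydroxycyclohex-1-en-1-yl]methyl benzoate | O=C(OCC1=C[C@H](O)[C@H](O)[C@H](OC(=O)c2ccccc2)[C@@H]1O)c1ccccc1 | target

C4 and C5 keep the spatial arrangement set in step 5 through to 13. Their descriptors change (4R,5S in 9 and 10; 4R,5R in 11 and 12; 4S,5R in 13) only because the ranking of their neighbours changes.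

## Step count and least certain steps

Total step count: 9. Longest linear sequence: 9 steps (1 to 13); 4 and 6 are used as purchased.

Step 5 (key step, proposed method).
- Most likely failure: poor facial selectivity. The stereogenic carbons of the auxiliary are three bonds from C4 and its phenyl groups point away from the dienone faces, so the two faces of C4=C5 differ only slightly. Over-oxidation by the metal-oxo reagent is the second concern.
- Fallback (known chemistry, from 7 back to 9): induction is no longer relied on and the ketal is used as a covalently bound resolving group. The enone dihydroxylation is run for conversion only. The wanted diol 9 is separated by chromatography or crystallisation from its diastereomer [(9R,10S)-9,10-dihydroxy-8-oxo-trans-2,3-diphenyl-1,4-dioxaspiro[4.5]dec-6-en-7-yl]methyl benzoate F1, which is set aside. The route rejoins at 9.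

Step 6.
- Most likely failure: loss of regiocontrol or of C5 integrity during acylation (O4 or double acylation, enolisation next to the ketone), because the α-ketol is base-sensitive.
- Fallback (from 9 back to 11): the order of reduction and acylation is reversed and the ester is placed under stereoelectronic control. Luche reduction of 9 (NaBH4, CeCl3·7H2O, MeOH, −78 °C) should give the all-cis triol [(8R,9R,10R)-8,9,10-trihydroxy-trans-2,3-diphenyl-1,4-dioxaspiro[4.5]dec-6-en-7-yl]methyl benzoate F2. Trimethyl orthobenzoate with catalytic camphorsulfonic acid converts F2 into the cyclic orthobenzoate across O5 and O6, the 2-methoxy-2-phenyl-1,3-dioxolane of F2 (mixture at the orthoester carbon) F3. Mild aqueous acetic acid opens F3 with the acyl group left on the axial oxygen, which in the favoured half-chair of an all-cis 1,2,3-triol is the central O5. This gives 11.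

Step 9.
- Most likely failure: migration of the O5 benzoate to O4 or O6, or β-elimination of benzoate from 12, in the alkoxide-containing medium; hydride addition syn to O4 is a lesser risk.
- Fallback (from 11 back to 13): the flanking hydroxyls are capped before the carbonyl is unmasked. TBSOTf and 2,6-lutidine convert 11 into its 4,6-bis-O-(tert-butyldimethylsilyl) ether F4. Hydrolysis of the ketal on acidic clay (montmorillonite K-10, wet CH2Cl2) gives the bis-silylated enone, the 4,6-bis-O-(tert-butyldimethylsilyl) ether of 12, F5. Luche reduction, now directed by three bulky cis substituents and without vicinal alkoxides, gives the 4,6-bis-O-(tert-butyldimethylsilyl) ether of 13, F6. HF·pyridine in THF (non-basic) removes both silyl groups to give 13.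

Step 7.
- Most likely failure: hydride delivery syn to O5 if the half-chair with a pseudo-equatorial benzoate and chelation by trivalent cerium dominate, giving the C6 epimer.
- Fallback (from 10 back to 11, no new compound, F0): substrate control is replaced by catalyst control in a Corey–Bakshi–Shibata reduction with (R)-2-methyl-CBS-oxazaborolidine and catecholborane in toluene at −78 °C. This enantiomer is the one the usual model predicts to deliver hydride opposite O5 when the α-substituted alkenyl arm C1 acts as the larger group.

## Further compounds

F1 | step 5 | [(9R,10S)-9,10-dihydroxy-8-oxo-trans-2,3-diphenyl-1,4-dioxaspiro[4.5]dec-6-en-7-yl]methyl benzoate | O=C1[C@H](O)[C@H](O)C2(OC(c3ccccc3)C(c3ccccc3)O2)C=C1COC(=O)c1ccccc1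
F2 | step 6 | [(8R,9R,10R)-8,9,10-trihydroxy-trans-2,3-diphenyl-1,4-dioxaspiro[4.5]dec-6-en-7-yl]methyl benzoate | O=C(OCC1=CC2(OC(c3ccccc3)C(c4ccccc4)O2)[C@H](O)[C@H](O)[C@@H]1O)c5ccccc5
F3 | step 6 | cyclic orthobenzoate (2-methoxy-2-phenyl-1,3-dioxolane) across O5 and O6 of F2, mixture at the orthoester carbon | O=C(OCC1=CC2(OC(c3ccccc3)C(c4ccccc4)O2)[C@H](O)[C@H](OC5(OC)c6ccccc6)[C@@H]1O5)c7ccccc7
F0 | step 7 | none | none
F4 | step 9 | 4,6-bis-O-(tert-butyldimethylsilyl) ether of 11 | O=C(OCC1=CC2(OC(c3ccccc3)C(c4ccccc4)O2)[C@H](O[Si](C)(C)C(C)(C)C)[C@H](OC(=O)c5ccccc5)[C@@H]1O[Si](C)(C)C(C)(C)C)c6ccccc6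
F5 | step 9 | 4,6-bis-O-(tert-butyldimethylsilyl) ether of 12 | O=C(OCC1=CC(=O)[C@H](O[Si](C)(C)C(C)(C)C)[C@H](OC(=O)c2ccccc2)[C@@H]1O[Si](C)(C)C(C)(C)C)c1ccccc1
F6 | step 9 | 4,6-bis-O-(tert-butyldimethylsilyl) ether of 13 | O=C(OCC1=C[C@H](O)[C@H](O[Si](C)(C)C(C)(C)C)[C@H](OC(=O)c2ccccc2)[C@@H]1O[Si](C)(C)C(C)(C)C)c1ccccc1
A1 | alternative 1 | furan | c1ccoc1
A2 | alternative 1 | 3-acryloyloxazolidin-2-one | C=CC(=O)N1CCOC1=O
A3 | alternative 1 | 3-[(1R,2R,4R)-7-oxabicyclo[2.2.1]hept-5-ene-2-carbonyl]oxazolidin-2-one (endo adduct) | O=C(N1CCOC1=O)[C@@H]1C[C@@H]2C=C[C@H]1O2
A4 | alternative 1 | 3-[(5R)-5-hydroxycyclohexa-1,3-diene-1-carbonyl]oxazolidin-2-one | O=C(N1CCOC1=O)C1=CC=C[C@H](O)C1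
A5 | alternative 2 | (1E,3E)-1,4-diacetoxybuta-1,3-diene | CC(=O)O/C=C/C=C/OC(C)=O
A6 | alternative 2 | vinylene carbonate | O=C1OC=CO1
A7 | alternative 2 | meso all-cis 3,6-diacetoxycyclohex-1-ene-4,5-diyl carbonate | C1=C[C@H](OC(C)=O)[C@@H]2OC(=O)O[C@@H]2[C@@H]1OC(C)=O
A8 | alternative 3 | bromobenzene | Brc1ccccc1
A9 | alternative 3 | (1S,2S)-3-bromocyclohexa-3,5-diene-1,2-diol | BrC1=CC=C[C@H](O)[C@@H]1O
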